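**Plan**
- Retrosynthetic cuts, in order: the five O–CH3 bonds and the acetals; O1–C2 of the chroman; C2–C1′ to the B ring; C2–C3 (one carbon inserted into a C3–B bond); then, in one operation, C4–C4a and C3–CH(CH3)2.
- Enabling feature: chroman C4 carries the A-ring carbon C4a and an isobutyl group, and the adjacent C3 carries an isopropyl group. This is the pattern left by adding an aryl group and isopropyl across iBuCH=CH–B.
- Forward: A-ring aryl iodide, Z-alkenylboron and isopropyllithium give the acyclic C3–C4 unit; C3–B becomes C3–CHO; debenzylation folds it to a lactol; the B-ring aryllithium opens the lactol; acid closes the pyran ring (the only ring formed) last; global demethylation.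
- Stereochemistry: C4 from the chiral ligand on palladium; C3 from anti addition across the Z alkene, kept through boron-to-carbon migration with retention; C2 from closure of a benzylic cation trans to the C3 isopropyl group. The target is (2R,3R,4S): 2,3-trans, 3,4-cis.

Key step: step 6

Assumption: one enantiomer of MandyPhos delivers the aryl group to the alkene face leading to the (3R,4S) boronate of step 6; that enantiomer is chosen by trial.

**Route**

Step 1
Reactants: 1 4-hydroxy-2,6-dimethoxybenzaldehyde
Product: 2 4-hydroxy-3-iodo-2,6-dimethoxybenzaldehyde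
Conditions: NIS (1.0 equiv), TFA (cat.), MeCN, 0 °C to rt
Reagents that add atoms: N-iodosuccinimide, O=C1CCC(=O)N1I
Why: Electrophilic aromatic iodination ortho to the free phenol; the two open positions are equivalent by symmetry, and one equivalent of reagent on the formyl-deactivated ring should stop at the mono-iodide.

Step 2
Reactants: 2 4-hydroxy-3-iodo-2,6-dimethoxybenzaldehyde
Product: 3 4-(benzyloxy)-3-iodo-2,6-dimethoxybenzaldehyde
Conditions: BnBr, K2CO3, DMF, rt
Reagents that add atoms: benzyl bromide, BrCc1ccccc1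
Why: Williamson etherification of the acidic para-formyl phenol; the benzyl ether marks the oxygen that later becomes O1 and is removable without acid.

Step 3
Reactants: 3 4-(benzyloxy)-3-iodo-2,6-dimethoxybenzaldehyde
Product: 4 2-[4-(benzyloxy)-3-iodo-2,6-dimethoxyphenyl]-1,3-dioxolane
Conditions: HOCH2CH2OH, p-TsOH (cat.), toluene, reflux, Dean–Stark
Reagents that add atoms: ethylene glycol, OCCO
Why: Acid-catalysed acetalisation with azeotropic removal of water masks the aldehyde against the organolithium and carbenoid reagents used later.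

Step 4
Reactants: 5 acenaphthylene-1,2-dione
Product: 6 cis-1,2-dimethyl-1,2-dihydroacenaphthylene-1,2-diol (meso, "mac diol")
Conditions: AlMe3 (2.5 equiv), toluene, 0 °C to rt; then H2O; recrystallisation
Reagents that add atoms: trimethylaluminium, C[Al](C)C
Why: Double 1,2-addition of methyl to the 1,2-dione; aluminium held between the first alkoxide and the remaining carbonyl shields that face, so the second methyl should enter from the methyl-bearing side and give the cis diol.

Step 5
Reactants: 7 4-methylpent-1-yne; 6 cis-1,2-dimethyl-1,2-dihydroacenaphthylene-1,2-diol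
Product: 9 (Z)-4-methylpent-1-enylboronic acid mac ester, via catechol (Z)-alkenylboronate 8 (not isolated)
Conditions: catecholborane, [Rh(cod)Cl]2 (1.5 mol%), P(i-Pr)3 (6 mol%), Et3N (1 equiv), cyclohexane, rt; then 6, rt
Reagents that add atoms: catecholborane, B1Oc2ccccc2O1
Why: Rhodium(I)/trialkylphosphine/amine-catalysed trans-hydroboration of a terminal alkyne runs through a rhodium vinylidene and gives the Z-1-alkenyl catechol boronate 8, whose labile catechol is then exchanged for the 1,2-diol 6.

Step 6
Reactants: 9 (Z)-4-methylpent-1-enylboronic acid mac ester; 10 isopropyllithium; 4 2-[4-(benzyloxy)-3-iodo-2,6-dimethoxyphenyl]-1,3-dioxolane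
Product: 12 mac ester of (3R,4S)-4-[6-(benzyloxy)-3-(1,3-dioxolan-2-yl)-2,4-dimethoxyphenyl]-2,6-dimethylheptan-3-ylboronic acid, via lithium alkenyl(isopropyl)borate 11 (not isolated)
Conditions: 9 (1.2 equiv), halide-free i-PrLi (1.15 equiv), Et2O, −78 to 0 °C; remove solvent; 4 (1.0 equiv), Pd(OAc)2 (3 mol%), MandyPhos (3.6 mol%, enantiomer giving 12), KOTf (2 equiv), THF, 60 °C
Reagents that add atoms: none
Why: Isopropyllithium adds to boron of 9 to give ate complex 11; oxidative addition of 4 to Pd(0), removal of iodide as KI by the triflate salt and binding of the cationic arylpalladium(II) to the alkene then trigger a 1,2-shift of isopropyl from boron to the boron-bearing carbon anti to palladium, and C–C reductive elimination from the β-boryl alkyl(aryl)palladium joins the aryl carbon to the isobutyl-bearing carbon with retention. The closest known reaction is the palladium/MandyPhos conjunctive cross-coupling of β-substituted alkenyl B(mac) ate complexes with aryl electrophiles. No ring closes in this step. The aryl-bearing stereocentre (later chroman C4) is set by the chiral bisphosphine, which selects the alkene face that palladium binds; the boron-bearing stereocentre (later C3) follows from it through the stereospecific anti addition across the Z double bond, giving the (3R,4S) pair that becomes the 3,4-cis relationship. The step needs the 1,2-shift to outrun direct Suzuki transfer of the alkenyl or isopropyl group and β-hydride elimination: the hindered mac diol on boron disfavours transmetallation, the wide-bite-angle ligand speeds reductive elimination, and the iodide with triflate additive keeps the di-ortho-oxygenated arylpalladium cationic and reactive.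

Step 7
Reactants: 12 mac ester of (3R,4S)-4-[6-(benzyloxy)-3-(1,3-dioxolan-2-yl)-2,4-dimethoxyphenyl]-2,6-dimethylheptan-3-ylboronic acid
Product: 14 (2R,3S)-3-[6-(benzyloxy)-3-(1,3-dioxolan-2-yl)-2,4-dimethoxyphenyl]-5-methyl-2-(propan-2-yl)hexanal, via α-chloro boronic ester 13 (not isolated)
Conditions: CH2Cl2, n-BuLi, THF, −100 °C; add 12, −100 °C to rt; then 30% H2O2, aq NaHCO3, THF, 0 °C
Reagents that add atoms: dichloromethane, ClCCl; hydrogen peroxide, OO
Why: Matteson homologation, in which (dichloromethyl)lithium adds to boron and the C3 alkyl group migrates to the carbenoid carbon with retention of configuration; buffered peroxide oxidation of the α-chloro boronic ester 13 then collapses to the aldehyde under cold, weakly basic conditions that should spare the α-stereocentre and the acetal.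

Step 8
Reactants: 14 (2R,3S)-3-[6-(benzyloxy)-3-(1,3-dioxolan-2-yl)-2,4-dimethoxyphenyl]-5-methyl-2-(propan-2-yl)hexanal
Product: 15 (3R,4S)-6-(1,3-dioxolan-2-yl)-5,7-dimethoxy-4-(2-methylpropyl)-3-(propan-2-yl)chroman-2-ol (both C2 epimers)
Conditions: H2 (1 atm), 10% Pd/C, EtOAc, rt
Reagents that add atoms: none
Why: Hydrogenolysis of the aryl benzyl ether under neutral aprotic conditions frees the phenol, which closes onto the aldehyde as the six-membered lactol; the hindered aryl dioxolane and the aliphatic aldehyde are not expected to react under these mild conditions.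

Step 9
Reactants: 16 1,3,5-trimethoxybenzene
Product: 17 2,4,6-trimethoxybenzene-1,3-dicarbaldehyde
Conditions: Cl2CHOMe (2.5 equiv), TiCl4 (4 equiv), CH2Cl2, 0 °C to rt; then aq HCl
Reagents that add atoms: dichloromethyl methyl ether, COC(Cl)Cl; water, O
Why: Rieche formylation (Friedel–Crafts reaction of the dichloromethyl methyl ether–TiCl4 complex, hydrolysed on work-up); three methoxy groups keep the ring reactive enough for a second formylation, and limiting the reagent leaves the third position open.

Step 10
Reactants: 17 2,4,6-trimethoxybenzene-1,3-dicarbaldehyde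
Product: 18 5-bromo-2,4,6-trimethoxybenzene-1,3-dicarbaldehyde
Conditions: NBS, TFA (cat.), MeCN, rt
Reagents that add atoms: N-bromosuccinimide, O=C1CCC(=O)N1Br
Why: Electrophilic aromatic bromination at the only remaining ring position, which is ortho or para to all three methoxy groups and meta to both aldehydes.

Step 11
Reactants: 18 5-bromo-2,4,6-trimethoxybenzene-1,3-dicarbaldehyde
Product: 19 2,2'-(5-bromo-2,4,6-trimethoxy-1,3-phenylene)bis(1,3-dioxolane)
Conditions: HOCH2CH2OH, p-TsOH (cat.), toluene, reflux, Dean–Stark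
Reagents that add atoms: ethylene glycol, OCCO
Why: Twofold acid-catalysed acetalisation protects both aldehydes so that the ring can serve as an aryllithium and, later, as a cation-stabilising aryl group.

Step 12
Reactants: 19 2,2'-(5-bromo-2,4,6-trimethoxy-1,3-phenylene)bis(1,3-dioxolane); 15 (3R,4S)-6-(1,3-dioxolan-2-yl)-5,7-dimethoxy-4-(2-methylpropyl)-3-(propan-2-yl)chroman-2-ol
Product: 21 (2R,3S)-1-[3,5-bis(1,3-dioxolan-2-yl)-2,4,6-trimethoxyphenyl]-3-[3-(1,3-dioxolan-2-yl)-6-hydroxy-2,4-dimethoxyphenyl]-5-methyl-2-(propan-2-yl)hexan-1-ol (both C1 epimers), via aryllithium 20 (not isolated)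
Conditions: 19 (2.6 equiv), n-BuLi (2.5 equiv), THF, −78 °C; then 15, −78 to 0 °C; then H2O
Reagents that add atoms: none
Why: Bromine–lithium exchange gives aryllithium 20, one equivalent of which deprotonates the lactol while a second adds 1,2 to the ring-opened phenoxide aldehyde (the established aryl-metal opening of 2-chromanols used in flavan synthesis); the carbinol configuration is left uncontrolled because the next step erases it.

Step 13
Reactants: 21 (2R,3S)-1-[3,5-bis(1,3-dioxolan-2-yl)-2,4,6-trimethoxyphenyl]-3-[3-(1,3-dioxolan-2-yl)-6-hydroxy-2,4-dimethoxyphenyl]-5-methyl-2-(propan-2-yl)hexan-1-ol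
Product: 23 5-[(2R,3R,4S)-6-formyl-5,7-dimethoxy-4-(2-methylpropyl)-3-(propan-2-yl)chroman-2-yl]-2,4,6-trimethoxybenzene-1,3-dicarbaldehyde, via chroman tris(dioxolane) 22 (not isolated)
Conditions: CSA (10 mol%), CH2Cl2, 0 °C; then 1 M aq HCl, THF, rt
Reagents that add atoms: water, O
Why: Acid ionises the ortho,para-trioxygenated benzylic alcohol to a stabilised cation that the phenol captures in a six-membered SN1 etherification (the flavan closure), placing the aryl group trans to the C3 isopropyl group, with reversible ionisation correcting any cis isomer; aqueous acid then hydrolyses the three dioxolanes.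

Step 14
Reactants: 23 5-[(2R,3R,4S)-6-formyl-5,7-dimethoxy-4-(2-methylpropyl)-3-(propan-2-yl)chroman-2-yl]-2,4,6-trimethoxybenzene-1,3-dicarbaldehyde
Product: 24 5-[(2R,3R,4S)-6-formyl-5,7-dihydroxy-4-(2-methylpropyl)-3-(propan-2-yl)-3,4-dihydro-2H-chromen-2-yl]-2,4,6-trihydroxybenzene-1,3-dicarbaldehyde (target)
Conditions: BBr3 (excess), CH2Cl2, −78 °C to rt; then H2O
Reagents that add atoms: none
Why: Boron tribromide cleavage of aryl methyl ethers (complexation, then bromide attack at methyl); all five ethers lie ortho to a formyl group, the aldehydes are held as boron chelates until work-up, and the C2–O1 ether should survive because the diformylated B ring no longer stabilises a benzylic cation.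

**Compound list**

1 | 4-hydroxy-2,6-dimethoxybenzaldehyde | COc1cc(O)cc(OC)c1C=O | starting material
2 | 4-hydroxy-3-iodo-2,6-dimethoxybenzaldehyde | O=Cc1c(OC)c(I)c(O)cc1OC | intermediate
3 | 4-(benzyloxy)-3-iodo-2,6-dimethoxybenzaldehyde | O=Cc1c(OC)c(I)c(OCc2ccccc2)cc1OC | intermediate
4 | 2-[4-(benzyloxy)-3-iodo-2,6-dimethoxyphenyl]-1,3-dioxolane | COc1cc(OCc2ccccc2)c(I)c(OC)c1C1OCCO1 | intermediate
5 | acenaphthylene-1,2-dione (acenaphthoquinone) | O=C1C(=O)c2cccc3cccc1c23 | starting material
6 | cis-1,2-dimethyl-1,2-dihydroacenaphthylene-1,2-diol (meso, "mac diol") | C[C@@]1(O)[C@](C)(O)c2cccc3cccc1c23 | intermediate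
7 | 4-methylpent-1-yne | CC(C)CC#C | starting material
8 | 2-[(Z)-4-methylpent-1-enyl]-1,3,2-benzodioxaborole | CC(C)C/C=C\B1Oc2ccccc2O1 | intermediate
9 | (Z)-4-methylpent-1-enylboronic acid ester of diol 6 (mac ester) | CC(C)C/C=C\B1O[C@]2(C)c3cccc4cccc(c34)[C@]2(C)O1 | intermediate
10 | isopropyllithium | [Li]C(C)C | starting material
11 | lithium isopropyl[(Z)-4-methylpent-1-enyl]borate of diol 6 (ate complex, configuration at boron not defined) | [Li+].CC(C)C/C=C\[B-]1(C(C)C)O[C@]2(C)c3cccc4cccc(c34)[C@]2(C)O1 | intermediate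
12 | mac ester of (3R,4S)-4-[6-(benzyloxy)-3-(1,3-dioxolan-2-yl)-2,4-dimethoxyphenyl]-2,6-dimethylheptan-3-ylboronic acid | CC(C)C[C@H](c1c(OCc2ccccc2)cc(OC)c(C2OCCO2)c1OC)[C@@H](C(C)C)B1O[C@]2(C)c3cccc4cccc(c34)[C@]2(C)O1 | intermediate
13 | mac ester of (2R,3S)-3-[6-(benzyloxy)-3-(1,3-dioxolan-2-yl)-2,4-dimethoxyphenyl]-1-chloro-5-methyl-2-(propan-2-yl)hexylboronic acid (both C1 epimers) | CC(C)C[C@H](c1c(OCc2ccccc2)cc(OC)c(C2OCCO2)c1OC)[C@@H](C(C)C)C(Cl)B1O[C@]2(C)c3cccc4cccc(c34)[C@]2(C)O1 | intermediate
14 | (2R,3S)-3-[6-(benzyloxy)-3-(1,3-dioxolan-2-yl)-2,4-dimethoxyphenyl]-5-methyl-2-(propan-2-yl)hexanal | CC(C)C[C@H](c1c(OCc2ccccc2)cc(OC)c(C2OCCO2)c1OC)[C@@H](C(C)C)C=O | intermediate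
15 | (3R,4S)-6-(1,3-dioxolan-2-yl)-5,7-dimethoxy-4-(2-methylpropyl)-3-(propan-2-yl)chroman-2-ol (both C2 epimers) | CC(C)C[C@@H]1c2c(cc(OC)c(C3OCCO3)c2OC)OC(O)[C@@H]1C(C)C | intermediate
16 | 1,3,5-trimethoxybenzene | COc1cc(OC)cc(OC)c1 | starting material
17 | 2,4,6-trimethoxybenzene-1,3-dicarbaldehyde | COc1cc(OC)c(C=O)c(OC)c1C=O | intermediate
18 | 5-bromo-2,4,6-trimethoxybenzene-1,3-dicarbaldehyde | COc1c(Br)c(OC)c(C=O)c(OC)c1C=O | intermediate
19 | 2,2'-(5-bromo-2,4,6-trimethoxy-1,3-phenylene)bis(1,3-dioxolane) | COc1c(Br)c(OC)c(C2OCCO2)c(OC)c1C1OCCO1 | intermediate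
20 | [3,5-bis(1,3-dioxolan-2-yl)-2,4,6-trimethoxyphenyl]lithium | COc1c([Li])c(OC)c(C2OCCO2)c(OC)c1C1OCCO1 | intermediate
21 | (2R,3S)-1-[3,5-bis(1,3-dioxolan-2-yl)-2,4,6-trimethoxyphenyl]-3-[3-(1,3-dioxolan-2-yl)-6-hydroxy-2,4-dimethoxyphenyl]-5-methyl-2-(propan-2-yl)hexan-1-ol (both C1 epimers) | CC(C)C[C@H](c1c(O)cc(OC)c(C2OCCO2)c1OC)[C@@H](C(C)C)C(O)c1c(OC)c(C2OCCO2)c(OC)c(C2OCCO2)c1OC | intermediate
22 | (2R,3R,4S)-2-[3,5-bis(1,3-dioxolan-2-yl)-2,4,6-trimethoxyphenyl]-6-(1,3-dioxolan-2-yl)-5,7-dimethoxy-4-(2-methylpropyl)-3-(propan-2-yl)chroman | CC(C)C[C@@H]1c2c(cc(OC)c(C3OCCO3)c2OC)O[C@@H](c2c(OC)c(C3OCCO3)c(OC)c(C3OCCO3)c2OC)[C@@H]1C(C)C | intermediate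
23 | 5-[(2R,3R,4S)-6-formyl-5,7-dimethoxy-4-(2-methylpropyl)-3-(propan-2-yl)chroman-2-yl]-2,4,6-trimethoxybenzene-1,3-dicarbaldehyde | CC(C)C[C@@H]1c2c(cc(OC)c(C=O)c2OC)O[C@@H](c2c(OC)c(C=O)c(OC)c(C=O)c2OC)[C@@H]1C(C)C | intermediate
24 | 5-[(2R,3R,4S)-6-formyl-5,7-dihydroxy-4-(2-methylpropyl)-3-(propan-2-yl)-3,4-dihydro-2H-chromen-2-yl]-2,4,6-trihydroxybenzene-1,3-dicarbaldehyde | CC(C)C[C@@H]1c2c(cc(O)c(C=O)c2O)O[C@@H](c2c(O)c(C=O)c(O)c(C=O)c2O)[C@@H]1C(C)C | target

**Step count**

Total: 14 steps. Longest linear sequence: 9 steps (steps 1, 2, 3, 6, 7, 8, 12, 13, 14, from compound 1).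

**Steps most likely to fail**

1. Step 6. The process at risk is the partition of the ate complex: transmetallation to the arylpalladium (Suzuki transfer of the alkenyl or isopropyl group) may outrun the 1,2-shift, and the di-ortho-oxygenated arylpalladium may bind the Z alkene slowly and with poor facial discrimination. The fallback replaces the three-component coupling by reagent-controlled lithiation–borylation. It sets out from 4: iodine–lithium exchange (n-BuLi, THF, −78 °C) and quench with 2-isopropoxy-4,4,5,5-tetramethyl-1,3,2-dioxaborolane would give the aryl pinacol boronate F1. Lithiated 3-methylbutyl 2,4,6-triisopropylbenzoate (s-BuLi, sparteine, Et2O, −78 °C) would be borylated with F1 and warmed to give, by 1,2-aryl shift with loss of the benzoate, the (R)-benzylic pinacol boronate F2. A second homologation of the same kind with lithiated 2-methylpropyl 2,4,6-triisopropylbenzoate would give the (3R,4S) pinacol boronate F3, the pinacol counterpart of 12. For each carbenoid the sparteine enantiomer is chosen by the known course of retentive borylation and invertive migration. F3 would be homologated and oxidised as in step 7, and the fallback comes back to the route at 14.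

2. Step 7. The process at risk is addition of the carbenoid to a boron atom flanked by an isopropyl group, a fully substituted benzylic carbon and the bulky diol; oxygen instead of carbon migration, or epimerisation of the α-branched aldehyde during oxidation, would also erode the result. The fallback brings C2 in as a vinyl carbon. It sets out from 12: Zweifel olefination (vinyllithium, THF, −78 °C; I2; NaOMe, MeOH) would give, with retention at the migrating carbon, the terminal alkene F4. Lemieux–Johnson cleavage (OsO4 cat., NaIO4, 2,6-lutidine, dioxane/H2O) then comes back to the route at 14.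

3. Step 14. The process at risk is Lewis-acid chemistry beyond ether cleavage: incomplete demethylation at the positions not assisted by chelation, opening of the benzylic C2–O1 bond with elimination or epimerisation, and bromination at the formyl carbons. The fallback replaces Lewis-acid cleavage by SN2 dealkylation at methyl. It sets out from 23: sodium ethanethiolate (DMF, 100–120 °C), then acidification, attacks only the methyl groups of the formyl-activated aryl ethers and comes back to the route at 24. No compound outside the list arises (none, F0).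

**Further compounds**

F1 | step 6 | 2-[4-(benzyloxy)-2,6-dimethoxy-3-(4,4,5,5-tetramethyl-1,3,2-dioxaborolan-2-yl)phenyl]-1,3-dioxolane | COc1cc(OCc2ccccc2)c(B2OC(C)(C)C(C)(C)O2)c(OC)c1C1OCCO1
F2 | step 6 | 2-{4-(benzyloxy)-2,6-dimethoxy-3-[(1R)-3-methyl-1-(4,4,5,5-tetramethyl-1,3,2-dioxaborolan-2-yl)butyl]phenyl}-1,3-dioxolane | CC(C)C[C@H](c1c(OCc2ccccc2)cc(OC)c(C2OCCO2)c1OC)B1OC(C)(C)C(C)(C)O1
F3 | step 6 | pinacol ester of (3R,4S)-4-[6-(benzyloxy)-3-(1,3-dioxolan-2-yl)-2,4-dimethoxyphenyl]-2,6-dimethylheptan-3-ylboronic acid | CC(C)C[C@H](c1c(OCc2ccccc2)cc(OC)c(C2OCCO2)c1OC)[C@@H](C(C)C)B1OC(C)(C)C(C)(C)O1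
F4 | step 7 | (3S,4S)-4-[6-(benzyloxy)-3-(1,3-dioxolan-2-yl)-2,4-dimethoxyphenyl]-6-methyl-3-(propan-2-yl)hept-1-ene | CC(C)C[C@H](c1c(OCc2ccccc2)cc(OC)c(C2OCCO2)c1OC)[C@@H](C(C)C)C=C
F0 | step 14 | none | none
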